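The whole plan rests on making the benzene ring last. Its two para oxygens, on C2 and C5, are the exocyclic and the ring oxygen of a 4-bromo-2-silyloxyfuran whose four carbons become C2–C5 (bromine on C4). C1 and C6 are the triple bond of a terminal ynone. One Diels–Alder addition with in-flask opening of the oxygen bridge forms C1–C2 and C5–C6, closes the carbocycle and places acyl, bromine and both oxygens in a single operation. The precursor is a C12 ethynyl ketone carrying the silyl-protected (R) tertiary carbinol, reached from (R)-linalool by terminal hydration of its vinyl group, oxidation, ethynylation and re-oxidation.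

Key step: step 7

Assumption: the purchased (R)-(−)-linalool has the enantiomeric purity wanted in the product. It is to be assayed by chiral GC before use, because no step of the route can raise or lower it.

Step 1
Reactants: 1 (R)-(−)-linalool
Product: 2 (R)-3,7-dimethyl-3-(triethylsilyloxy)octa-1,6-diene
Conditions: TESOTf (1.2 equiv), 2,6-lutidine (2 equiv), CH2Cl2, −78 → 0 °C
Reagents that add atoms: triethylsilyl triflate, CC[Si](CC)(CC)OS(=O)(=O)C(F)(F)F
Why: Silyl triflate/2,6-lutidine O-silylation is the standard way to cap a hindered tertiary alcohol, runs cold and buffered so the tertiary allylic C–O bond does not ionise, and touches none of the four bonds at C3, so the (R) configuration is simply carried along.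

Step 2
Reactants: 2 (R)-3,7-dimethyl-3-(triethylsilyloxy)octa-1,6-diene
Product: 4 (R)-3,7-dimethyl-3-(triethylsilyloxy)oct-6-en-1-ol, via B-alkyl-9-BBN adduct 3 (not isolated)
Conditions: 9-BBN (0.5 M in THF, 1.2 equiv), 0 → 23 °C; then NaBO3·4H2O, H2O, 23 °C
Reagents that add atoms: sodium perborate tetrahydrate, [Na+].[O-]OB=O.O.O.O.O (supplies the hydroxyl oxygen of 4); 9-BBN, B1C2CCCC1CCC2 (its boron unit stays only in 3)
Why: In this Brown hydroboration–oxidation the bulky 9-BBN adds to the monosubstituted vinyl group much faster than to the trisubstituted C6=C7 alkene and puts boron on the terminal carbon, too far from the oxygen for beta-elimination, and perborate then replaces boron by hydroxyl under nearly neutral conditions that the TES ether tolerates.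

Step 3
Reactants: 4 (R)-3,7-dimethyl-3-(triethylsilyloxy)oct-6-en-1-ol
Product: 5 (R)-3,7-dimethyl-3-(triethylsilyloxy)oct-6-enal
Conditions: TEMPO (10 mol %), PhI(OAc)2 (1.1 equiv), CH2Cl2, 23 °C
Reagents that add atoms: none
Why: Oxoammonium-mediated (TEMPO/PhI(OAc)2) oxidation of a primary alcohol stops at the aldehyde in dry CH2Cl2, leaves prenyl-type alkenes and silyl ethers alone, and contains no base that could trigger E1cB loss of the beta silyloxy group.

Step 4
Reactants: 5 (R)-3,7-dimethyl-3-(triethylsilyloxy)oct-6-enal; 6 ethynylmagnesium bromide (0.5 M in THF, 1.5 equiv)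
Product: 7 (3RS,5R)-5,9-dimethyl-5-(triethylsilyloxy)dec-8-en-1-yn-3-ol (both C3 epimers)
Conditions: THF, −78 → 0 °C; sat. aq. NH4Cl
Reagents that add atoms: none
Why: Grignard 1,2-addition of a small, weakly basic acetylide to an unhindered aldehyde is faster than enolisation at low temperature, and the new carbinol centre may form as both epimers because step 5 turns it into a carbonyl carbon.

Step 5
Reactants: 7 (3RS,5R)-5,9-dimethyl-5-(triethylsilyloxy)dec-8-en-1-yn-3-ol
Product: 8 (R)-5,9-dimethyl-5-(triethylsilyloxy)dec-8-en-1-yn-3-one
Conditions: Dess–Martin periodinane (1.3 equiv), solid NaHCO3, CH2Cl2, 0 → 23 °C; pentane, filtration through SiO2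
Reagents that add atoms: none
Why: Dess–Martin oxidation converts secondary propargylic alcohols into ynones quickly under buffered, non-nucleophilic conditions, merges both epimers into one compound, and the non-aqueous filtration work-up keeps nucleophiles away from the exposed Michael acceptor.

Step 6
Reactants: 9 4-bromofuran-2(5H)-one
Product: 10 4-bromo-2-(tert-butyldimethylsilyloxy)furan
Conditions: TBSOTf (1.1 equiv), i-Pr2NEt (1.3 equiv), CH2Cl2, 0 °C; pentane, cold aq. NaHCO3 wash; bulb-to-bulb distillation (amine-free), used the same day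
Reagents that add atoms: tert-butyldimethylsilyl triflate, CC(C)(C)[Si](C)(C)OS(=O)(=O)C(F)(F)F
Why: Soft enolisation and O-silylation of a butenolide (silyl ketene acetal formation driven by aromatisation to the furan) is the standard entry to 2-silyloxyfurans, the hindered amine should not displace the vinylic bromide by addition–elimination, and no stereocentre is involved.

Step 7
Reactants: 8 (R)-5,9-dimethyl-5-(triethylsilyloxy)dec-8-en-1-yn-3-one; 10 4-bromo-2-(tert-butyldimethylsilyloxy)furan (1.5 equiv)
Product: 12 (R)-1-[4-bromo-2-(tert-butyldimethylsilyloxy)-5-hydroxyphenyl]-3,7-dimethyl-3-(triethylsilyloxy)oct-6-en-1-one, via 7-oxanorbornadiene cycloadduct 11 (not isolated)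
Conditions: dry toluene (1 M), Ar, 23 → 60 °C; then SiO2, CH2Cl2, 23 °C
Reagents that add atoms: none
Why: The donor-substituted furan 10 acts as diene and the acceptor-substituted alkyne of 8 as dienophile in a normal-electron-demand Diels–Alder reaction that is concerted but strongly asynchronous (or stepwise through a vinylogous Mukaiyama–Michael zwitterion collapsing to the same bicycle), the furan C5–terminal alkyne carbon bond (arene C5–C6) running ahead of the furan C2–acyl-bearing alkyne carbon bond (arene C2–C1). The six-membered carbocycle is thus closed by an intermolecular (4+2) cycloaddition, and in 11 the silyloxy-bearing bridgehead is a ketal carbon whose bond to the bridging oxygen ionises readily, so that loss of the proton from the other bridgehead gives arene 12, an isomer of 11 holding every atom of 8 and 10, in which the former ring oxygen is the free C5 phenol beside bromine. The closest known reaction type is the cycloaddition of 2-silyloxy- and 2-alkoxyfurans to acetylenic esters and ketones with spontaneous bridge opening to hydroquinone monoethers, here applied to a new diene and dienophile pair. The two bridgehead stereocentres of 11 form without control by the remote (R) centre, which does not matter because both become sp2 carbons on aromatisation, while the (R) carbinol carbon is a spectator. The selectivity needed is regiochemical and is doubly secured in the substrate: the C2 silyloxy donor (ortho rule) and the C4 bromine (para rule) both raise the HOMO coefficient at furan C5, which matches the large LUMO coefficient at the unsubstituted, sterically open alkyne terminus, so the acyl group lands ortho to OSi and para to Br. Chemoselectivity rests on the TES cap (no oxa-Michael closure to a dihydropyranone and no retro-aldol cleavage), on the unactivated C6=C7 alkene being a much poorer dienophile, and on amine-free diene used in excess so that the liberated phenol meets no residual ynone; any silyl scrambling between the two phenol oxygens is harmless because step 8 removes all silicon.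

Step 8
Reactants: 12 (R)-1-[4-bromo-2-(tert-butyldimethylsilyloxy)-5-hydroxyphenyl]-3,7-dimethyl-3-(triethylsilyloxy)oct-6-en-1-one
Product: 14 (R)-1-(4-bromo-2,5-dihydroxyphenyl)-3-hydroxy-3,7-dimethyloct-6-en-1-one (CNP0227808.2), via TES-protected hydroquinone 13 (not isolated)
Conditions: HF·pyridine, extra pyridine, THF, 0 → 23 °C (plastic vessel); pH 7 phosphate buffer
Reagents that add atoms: none
Why: Fluoride-driven desilylation with pyridine-buffered HF·pyridine cleaves the activated aryl silyl ether first and the tertiary TES ether more slowly, in a weakly acidic window where neither alkoxide-triggered retro-aldol cleavage nor acid-triggered dehydration and chromanone closure is expected, and the C–O bond at the stereocentre is never broken, so 14 keeps the (R) configuration.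

Compound list
1 | (R)-(−)-linalool | CC(C)=CCC[C@@](C)(O)C=C | starting material
2 | (R)-3,7-dimethyl-3-(triethylsilyloxy)octa-1,6-diene | CC(C)=CCC[C@@](C)(O[Si](CC)(CC)CC)C=C | intermediate
3 | 9-[(S)-3,7-dimethyl-3-(triethylsilyloxy)oct-6-en-1-yl]-9-borabicyclo[3.3.1]nonane (same spatial arrangement as 2; the descriptor reads S only because CH2CH2B ranks below the homoprenyl chain) | CC(C)=CCC[C@@](C)(O[Si](CC)(CC)CC)CCB1C2CCCC1CCC2 | intermediate (not isolated)
4 | (R)-3,7-dimethyl-3-(triethylsilyloxy)oct-6-en-1-ol | CC(C)=CCC[C@@](C)(O[Si](CC)(CC)CC)CCO | intermediate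
5 | (R)-3,7-dimethyl-3-(triethylsilyloxy)oct-6-enal | CC(C)=CCC[C@@](C)(O[Si](CC)(CC)CC)CC=O | intermediate
6 | ethynylmagnesium bromide | C#C[Mg]Br | starting material
7 | (3RS,5R)-5,9-dimethyl-5-(triethylsilyloxy)dec-8-en-1-yn-3-ol, both C3 epimers | CC(C)=CCC[C@@](C)(O[Si](CC)(CC)CC)CC(O)C#C | intermediate
8 | (R)-5,9-dimethyl-5-(triethylsilyloxy)dec-8-en-1-yn-3-one | CC(C)=CCC[C@@](C)(O[Si](CC)(CC)CC)CC(=O)C#C | intermediate
9 | 4-bromofuran-2(5H)-one | O=C1C=C(Br)CO1 | starting material
10 | 4-bromo-2-(tert-butyldimethylsilyloxy)furan | CC(C)(C)[Si](C)(C)Oc1cc(Br)co1 | intermediate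
11 | (R)-1-[5-bromo-1-(tert-butyldimethylsilyloxy)-7-oxabicyclo[2.2.1]hepta-2,5-dien-2-yl]-3,7-dimethyl-3-(triethylsilyloxy)oct-6-en-1-one, both bridgehead diastereomers | CC(C)=CCC[C@@](C)(O[Si](CC)(CC)CC)CC(=O)C1=CC2OC1(O[Si](C)(C)C(C)(C)C)C=C2Br | intermediate (not isolated)
12 | (R)-1-[4-bromo-2-(tert-butyldimethylsilyloxy)-5-hydroxyphenyl]-3,7-dimethyl-3-(triethylsilyloxy)oct-6-en-1-one | CC(C)=CCC[C@@](C)(O[Si](CC)(CC)CC)CC(=O)c1cc(O)c(Br)cc1O[Si](C)(C)C(C)(C)C | intermediate
13 | (R)-1-(4-bromo-2,5-dihydroxyphenyl)-3,7-dimethyl-3-(triethylsilyloxy)oct-6-en-1-one | CC(C)=CCC[C@@](C)(O[Si](CC)(CC)CC)CC(=O)c1cc(O)c(Br)cc1O | intermediate (not isolated)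
14 | (R)-1-(4-bromo-2,5-dihydroxyphenyl)-3-hydroxy-3,7-dimethyloct-6-en-1-one (CNP0227808.2) | CC(C)=CCC[C@@](C)(O)CC(=O)c1cc(O)c(Br)cc1O | target

Total step count: 8.
Longest linear sequence: 7 steps from (R)-linalool (steps 1–5, 7 and 8). Step 6 is a one-step side branch, timed to finish on the day of step 7.

Steps most likely to fail

Step 7.
- **What may go wrong:** The bromine weakens the furan as a donor, so the cycloaddition may lag behind hydrolysis of the labile diene by adventitious water. The partners may also join only at furan C5 and then transfer the silyl group, stopping at an open conjugate adduct without forming the second bond.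
- **Fallback:** The arene is bought instead of built, which also dispenses with diene 10. The fallback sets out from aldehyde 5 and comes back to the route at 13, the in-flask intermediate of step 8.
- Commercial 2,5-dibromohydroquinone is silylated on both oxygens (TBSCl, imidazole, DMF) to give 1,4-dibromo-2,5-bis(tert-butyldimethylsilyloxy)benzene F1.
- Both bromines of F1 are equivalent, so one bromine–magnesium exchange with i-PrMgCl·LiCl in THF gives [4-bromo-2,5-bis(tert-butyldimethylsilyloxy)phenyl]magnesium chloride F2. Magnesium is preferred to lithium to suppress O-to-C silyl migration.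
- Addition of this reagent to 5 gives (1RS,3R)-1-[4-bromo-2,5-bis(tert-butyldimethylsilyloxy)phenyl]-3,7-dimethyl-3-(triethylsilyloxy)oct-6-en-1-ol F3 as both epimers.
- Dess–Martin oxidation then gives (R)-1-[4-bromo-2,5-bis(tert-butyldimethylsilyloxy)phenyl]-3,7-dimethyl-3-(triethylsilyloxy)oct-6-en-1-one F4.
- Under the HF·pyridine conditions of step 8 both phenols are freed first, which gives 13, and the carbinol follows.

Step 8.
- **What may go wrong:** Removal of the hindered tertiary silyl ether may need long exposure. During that time, dehydration of the tertiary carbinol followed by closure of the ortho phenol onto the resulting enone may compete, as may retro-aldol fragmentation on work-up.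
- **Fallback:** The tertiary oxygen is unmasked before any carbonyl group exists. The fallback sets out from propargylic alcohol 7 and comes back at 14.
- TBAF in THF, harmless at this stage, gives (3RS,5R)-5,9-dimethyldec-8-en-1-yne-3,5-diol F5.
- Activated MnO2 in CH2Cl2 oxidises only the secondary propargylic alcohol to give (R)-5-hydroxy-5,9-dimethyldec-8-en-1-yn-3-one F6. Ketones of this type are isolable under neutral conditions and need acid, base or metal catalysis to cyclise.
- Heating with 10 in toluene as in step 7 passes through the hydroxy-bearing 7-oxanorbornadiene cycloadduct F7 (not isolated) to give (R)-1-[4-bromo-2-(tert-butyldimethylsilyloxy)-5-hydroxyphenyl]-3-hydroxy-3,7-dimethyloct-6-en-1-one F8.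
- The single, activated aryl silyl ether of F8 is then removed by brief treatment with Et3N·3HF in THF at 0 °C to give 14.

Step 5.
- **What may go wrong:** The unsubstituted ynone may be lost during oxidation or isolation. The routes are conjugate addition of acetate or water, oligomerisation, or E1cB loss of the beta silyloxy group.
- **Fallback:** The alkyne is carried capped and released only at the last moment. The fallback sets out from aldehyde 5 and comes back at 8.
- Commercial lithium (trimethylsilyl)acetylide adds to 5 in THF at −78 °C to give (3RS,5R)-5,9-dimethyl-5-(triethylsilyloxy)-1-(trimethylsilyl)dec-8-en-1-yn-3-ol F9.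
- Dess–Martin oxidation gives the storable (R)-5,9-dimethyl-5-(triethylsilyloxy)-1-(trimethylsilyl)dec-8-en-1-yn-3-one F10.
- Directly before step 7 the activated C(sp)–Si bond is cleaved with dilute aqueous Na2B4O7 in methanol at 23 °C. These conditions spare the TES ether and deliver 8.

Further compounds
F1 | step 7 | 1,4-dibromo-2,5-bis(tert-butyldimethylsilyloxy)benzene | CC(C)(C)[Si](C)(C)Oc1cc(Br)c(O[Si](C)(C)C(C)(C)C)cc1Br
F2 | step 7 | [4-bromo-2,5-bis(tert-butyldimethylsilyloxy)phenyl]magnesium chloride | CC(C)(C)[Si](C)(C)Oc1cc(Br)c(O[Si](C)(C)C(C)(C)C)cc1[Mg]Cl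
F3 | step 7 | (1RS,3R)-1-[4-bromo-2,5-bis(tert-butyldimethylsilyloxy)phenyl]-3,7-dimethyl-3-(triethylsilyloxy)oct-6-en-1-ol | CC(C)=CCC[C@@](C)(O[Si](CC)(CC)CC)CC(O)c1cc(O[Si](C)(C)C(C)(C)C)c(Br)cc1O[Si](C)(C)C(C)(C)C
F4 | step 7 | (R)-1-[4-bromo-2,5-bis(tert-butyldimethylsilyloxy)phenyl]-3,7-dimethyl-3-(triethylsilyloxy)oct-6-en-1-one | CC(C)=CCC[C@@](C)(O[Si](CC)(CC)CC)CC(=O)c1cc(O[Si](C)(C)C(C)(C)C)c(Br)cc1O[Si](C)(C)C(C)(C)C
F5 | step 8 | (3RS,5R)-5,9-dimethyldec-8-en-1-yne-3,5-diol | CC(C)=CCC[C@@](C)(O)CC(O)C#C
F6 | step 8 | (R)-5-hydroxy-5,9-dimethyldec-8-en-1-yn-3-one | CC(C)=CCC[C@@](C)(O)CC(=O)C#C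
F7 | step 8 | (R)-1-[5-bromo-1-(tert-butyldimethylsilyloxy)-7-oxabicyclo[2.2.1]hepta-2,5-dien-2-yl]-3-hydroxy-3,7-dimethyloct-6-en-1-one | CC(C)=CCC[C@@](C)(O)CC(=O)C1=CC2OC1(O[Si](C)(C)C(C)(C)C)C=C2Br
F8 | step 8 | (R)-1-[4-bromo-2-(tert-butyldimethylsilyloxy)-5-hydroxyphenyl]-3-hydroxy-3,7-dimethyloct-6-en-1-one | CC(C)=CCC[C@@](C)(O)CC(=O)c1cc(O)c(Br)cc1O[Si](C)(C)C(C)(C)C
F9 | step 5 | (3RS,5R)-5,9-dimethyl-5-(triethylsilyloxy)-1-(trimethylsilyl)dec-8-en-1-yn-3-ol | CC(C)=CCC[C@@](C)(O[Si](CC)(CC)CC)CC(O)C#C[Si](C)(C)C
F10 | step 5 | (R)-5,9-dimethyl-5-(triethylsilyloxy)-1-(trimethylsilyl)dec-8-en-1-yn-3-one | CC(C)=CCC[C@@](C)(O[Si](CC)(CC)CC)CC(=O)C#C[Si](C)(C)C
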